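The dihydro-1,4-dioxine ring (benzodioxine locants: C2 bears CH2OH, C3 the aryl group) is opened at the C2–C3 bond and at the aryl ether bond O4–C4a. This turns C3–O4 into the carbonyl group of a protected 5-hydroxyvanillin, and C2, flanked by O1 and the hydroxymethyl carbon, into the α-carbon of a chiral aryloxyacetyl imide whose arene carries iodine at C4a. In one flask an Evans boron aldol reaction sets both stereocentres and the new C3 hydroxyl is closed onto the iodoarene by CuI-catalysed O-arylation, a formal [4+2] annulation of the aldehyde. The precursor is the (S)-4-benzyloxazolidinone glycolate of 4-bromo-2-iodo-6-methoxyphenol; its bromine later carries the propenal chain.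

Key step: step 4

Remark: compound 3 is taken as a catalogue compound, and the crude aldol adduct of step 4 is carried into the copper stage without purification, so both stages count as one operation.

Step 1
Reactants: 1 4-bromo-2-methoxyphenol
Product: 2 4-bromo-2-iodo-6-methoxyphenol
Conditions: NIS, TsOH·H2O (cat.), MeCN, 0 °C to rt
Reagents that add atoms: N-iodosuccinimide, O=C1CCC(=O)N1I
Why: Electrophilic aromatic iodination directed by the hydroxyl group, whose para position is blocked by bromine and one ortho position by methoxy, so iodine should enter at the only free ortho carbon.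

Step 2
Reactants: 2 4-bromo-2-iodo-6-methoxyphenol; 3 (4S)-4-benzyl-3-(chloroacetyl)-1,3-oxazolidin-2-one
Product: 4 (4S)-4-benzyl-3-[(4-bromo-2-iodo-6-methoxyphenoxy)acetyl]-1,3-oxazolidin-2-one
Conditions: K2CO3, NaI (cat.), acetone, 45 °C
Reagents that add atoms: none
Why: Williamson ether synthesis with Finkelstein activation, in which the phenoxide displaces the α-halide irreversibly while acyl transfer from the imide to the phenoxide is thermodynamically uphill; the auxiliary stereocentre is not involved.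

Step 3
Reactants: 5 3,4-dihydroxy-5-methoxybenzaldehyde
Product: 6 3-methoxy-4,5-bis(methoxymethoxy)benzaldehyde
Conditions: MOMCl, iPr2NEt, CH2Cl2, 0 °C to rt
Reagents that add atoms: chloromethyl methyl ether, COCCl
Why: O-Alkylation of both phenols (MOM protection) should give ethers that tolerate the boron enolate, base, hydride and palladium steps and are removed by aqueous acid at the end.

Step 4
Reactants: 4 (4S)-4-benzyl-3-[(4-bromo-2-iodo-6-methoxyphenoxy)acetyl]-1,3-oxazolidin-2-one; 6 3-methoxy-4,5-bis(methoxymethoxy)benzaldehyde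
Product: 10 (4S)-4-benzyl-3-{[(2S,3R)-6-bromo-8-methoxy-3-[3-methoxy-4,5-bis(methoxymethoxy)phenyl]-2,3-dihydro-1,4-benzodioxin-2-yl]carbonyl}-1,3-oxazolidin-2-one, via Z-boron enolate 7 (not isolated), via boron aldolate 8 (not isolated), via syn-aldol adduct 9 (not isolated)
Conditions: Bu2BOTf, iPr2NEt, CH2Cl2, −78 to 0 °C; 6, −78 to 0 °C; pH 7 buffer, MeOH, H2O2, 0 °C, extraction; crude in toluene: CuI (10 mol %), 3,4,7,8-tetramethyl-1,10-phenanthroline (20 mol %), K3PO4, 4 Å MS, 70 °C
Reagents that add atoms: none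
Why: Bu2BOTf/iPr2NEt should convert 4 into the Z-boron enolate 7, which adds to aldehyde 6 through a closed chair (Zimmerman–Traxler) transition state to form the C2–C3 bond as aldolate 8; oxidative release gives the free C3 alcohol 9, whose copper alkoxide should add oxidatively into the ortho C–I bond and form the O4–C4a bond by C–O reductive elimination. The closest known reaction types are the Evans syn-glycolate aldol reaction and the intramolecular Ullmann-type etherification of an aryl iodide, run back to back so that aldehyde 6 is annulated in a formal [4+2] sense. The dihydrodioxine ring closes as a six-membered ring in the exo mode, the alkoxide oxygen attacking the iodine-bearing arene carbon while iodide leaves outside the ring. Both stereocentres arise in the aldol stage: the benzyl group of the (4S)-oxazolidinone blocks one face of the dipole-minimised Z-enolate and the equatorial aryl group of 6 in the chair fixes the syn relation, which should give (2S,3R); the etherification breaks no bond at C2 or C3, so the syn adduct maps onto the trans-2,3-disubstituted ring. The step needs chemoselectivity for iodine over bromine, secured because the C–I bond is the more reactive toward monovalent copper and is the only halide within reach of the tethered alkoxide. Should base epimerise C2 after closure, equilibration would favour the same trans, diequatorial isomer.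

Step 5
Reactants: 10 (4S)-4-benzyl-3-{[(2S,3R)-6-bromo-8-methoxy-3-[3-methoxy-4,5-bis(methoxymethoxy)phenyl]-2,3-dihydro-1,4-benzodioxin-2-yl]carbonyl}-1,3-oxazolidin-2-one
Product: 11 [(2R,3R)-6-bromo-8-methoxy-3-[3-methoxy-4,5-bis(methoxymethoxy)phenyl]-2,3-dihydro-1,4-benzodioxin-2-yl]methanol
Conditions: LiBH4, H2O (1 equiv), THF, 0 °C
Reagents that add atoms: none
Why: Hydride reduction of the N-acyl oxazolidinone at the exocyclic carbonyl should release the auxiliary and give the primary alcohol faster than C2 can enolise, leaving the aryl bromide and MOM ethers untouched (the C2 descriptor changes to R only through the priority rules).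

Step 6
Reactants: 11 [(2R,3R)-6-bromo-8-methoxy-3-[3-methoxy-4,5-bis(methoxymethoxy)phenyl]-2,3-dihydro-1,4-benzodioxin-2-yl]methanol; 12 (E)-2-(3,3-diethoxyprop-1-en-1-yl)-4,4,5,5-tetramethyl-1,3,2-dioxaborolane
Product: 15 (2E)-3-[(2R,3R)-3-(3,4-dihydroxy-5-methoxyphenyl)-2-(hydroxymethyl)-8-methoxy-2,3-dihydro-1,4-benzodioxin-6-yl]prop-2-enal, via coupled diethyl acetal 13 (not isolated), via MOM-protected enal 14 (not isolated)
Conditions: PdCl2(dppf) (5 mol %), K2CO3, dioxane/H2O, 85 °C; then 3 M HCl, THF, 45 °C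
Reagents that add atoms: water, O
Why: Suzuki–Miyaura coupling (oxidative addition of the aryl bromide to zerovalent palladium, transmetalation and reductive elimination with retention of the E geometry) should attach the three-carbon chain, after which aqueous acid hydrolyses the diethyl acetal to the enal and the two MOM acetals to the catechol without touching C2 or C3.

Compound list
1 | 4-bromo-2-methoxyphenol | COc1cc(Br)ccc1O | starting material
2 | 4-bromo-2-iodo-6-methoxyphenol | COc1cc(Br)cc(I)c1O | intermediate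
3 | (4S)-4-benzyl-3-(chloroacetyl)-1,3-oxazolidin-2-one | O=C(CCl)N1C(=O)OC[C@@H]1Cc1ccccc1 | starting material
4 | (4S)-4-benzyl-3-[(4-bromo-2-iodo-6-methoxyphenoxy)acetyl]-1,3-oxazolidin-2-one | O=C(COc1c(I)cc(Br)cc1OC)N1C(=O)OC[C@@H]1Cc1ccccc1 | intermediate
5 | 3,4-dihydroxy-5-methoxybenzaldehyde | COc1cc(C=O)cc(O)c1O | starting material
6 | 3-methoxy-4,5-bis(methoxymethoxy)benzaldehyde | COCOc1cc(C=O)cc(OC)c1OCOC | intermediate
7 | (4S)-4-benzyl-3-[(Z)-2-(4-bromo-2-iodo-6-methoxyphenoxy)-1-[(dibutylboranyl)oxy]ethenyl]-1,3-oxazolidin-2-one | CCCCB(CCCC)O/C(=C\Oc1c(I)cc(Br)cc1OC)N1C(=O)OC[C@@H]1Cc1ccccc1 | intermediate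
8 | (4S)-4-benzyl-3-[(2S,3R)-2-(4-bromo-2-iodo-6-methoxyphenoxy)-3-[(dibutylboranyl)oxy]-3-[3-methoxy-4,5-bis(methoxymethoxy)phenyl]propanoyl]-1,3-oxazolidin-2-one | O=C([C@@H](Oc1c(I)cc(Br)cc1OC)[C@H](OB(CCCC)CCCC)c1cc(OC)c(OCOC)c(OCOC)c1)N1C(=O)OC[C@@H]1Cc1ccccc1 | intermediate
9 | (4S)-4-benzyl-3-[(2S,3R)-2-(4-bromo-2-iodo-6-methoxyphenoxy)-3-hydroxy-3-[3-methoxy-4,5-bis(methoxymethoxy)phenyl]propanoyl]-1,3-oxazolidin-2-one | O=C([C@@H](Oc1c(I)cc(Br)cc1OC)[C@H](O)c1cc(OC)c(OCOC)c(OCOC)c1)N1C(=O)OC[C@@H]1Cc1ccccc1 | intermediate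
10 | (4S)-4-benzyl-3-{[(2S,3R)-6-bromo-8-methoxy-3-[3-methoxy-4,5-bis(methoxymethoxy)phenyl]-2,3-dihydro-1,4-benzodioxin-2-yl]carbonyl}-1,3-oxazolidin-2-one | O=C([C@H]1Oc2c(OC)cc(Br)cc2O[C@@H]1c1cc(OC)c(OCOC)c(OCOC)c1)N1C(=O)OC[C@@H]1Cc1ccccc1 | intermediate
11 | [(2R,3R)-6-bromo-8-methoxy-3-[3-methoxy-4,5-bis(methoxymethoxy)phenyl]-2,3-dihydro-1,4-benzodioxin-2-yl]methanol | OC[C@H]1Oc2c(OC)cc(Br)cc2O[C@@H]1c1cc(OC)c(OCOC)c(OCOC)c1 | intermediate
12 | (E)-2-(3,3-diethoxyprop-1-en-1-yl)-4,4,5,5-tetramethyl-1,3,2-dioxaborolane | CCOC(OCC)/C=C/B1OC(C)(C)C(C)(C)O1 | starting material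
13 | [(2R,3R)-6-[(1E)-3,3-diethoxyprop-1-en-1-yl]-8-methoxy-3-[3-methoxy-4,5-bis(methoxymethoxy)phenyl]-2,3-dihydro-1,4-benzodioxin-2-yl]methanol | OC[C@H]1Oc2c(OC)cc(/C=C/C(OCC)OCC)cc2O[C@@H]1c1cc(OC)c(OCOC)c(OCOC)c1 | intermediate
14 | (2E)-3-[(2R,3R)-2-(hydroxymethyl)-8-methoxy-3-[3-methoxy-4,5-bis(methoxymethoxy)phenyl]-2,3-dihydro-1,4-benzodioxin-6-yl]prop-2-enal | OC[C@H]1Oc2c(OC)cc(/C=C/C=O)cc2O[C@@H]1c1cc(OC)c(OCOC)c(OCOC)c1 | intermediate
15 | (2E)-3-[(2R,3R)-3-(3,4-dihydroxy-5-methoxyphenyl)-2-(hydroxymethyl)-8-methoxy-2,3-dihydro-1,4-benzodioxin-6-yl]prop-2-enal | COc1cc([C@H]2Oc3cc(/C=C/C=O)cc(OC)c3O[C@@H]2CO)cc(O)c1O | target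

Total step count: 6. Longest linear sequence: 5 steps (steps 1, 2, 4, 5 and 6; step 3 is a one-step side branch).

Steps most likely to fail

Step 4. In the copper stage the base may trigger retro-aldol cleavage of the β-hydroxy imide, or attack of its alkoxide on the oxazolidinone carbonyl, before the ring closes. Either would lower the yield and erode the configuration at C3. The fallback sets out from 4 and 6 and comes back to the route at 11. The aldol reaction is run alone (Bu2BOTf, iPr2NEt, CH2Cl2, then buffered H2O2) and 9 is isolated. LiBH4 in THF/H2O at 0 °C removes the auxiliary first and should give (1R,2R)-2-(4-bromo-2-iodo-6-methoxyphenoxy)-1-[3-methoxy-4,5-bis(methoxymethoxy)phenyl]propane-1,3-diol F1. Selective silylation of the primary hydroxyl (TBDPSCl, imidazole, DMF, 0 °C) should give (1R,2R)-2-(4-bromo-2-iodo-6-methoxyphenoxy)-3-[(tert-butyldiphenylsilyl)oxy]-1-[3-methoxy-4,5-bis(methoxymethoxy)phenyl]propan-1-ol F2, which no longer has a base-labile aldol unit. Ullmann-type ring closure (CuI, 3,4,7,8-tetramethyl-1,10-phenanthroline, Cs2CO3, toluene, 100 °C) should give {[(2R,3R)-6-bromo-8-methoxy-3-[3-methoxy-4,5-bis(methoxymethoxy)phenyl]-2,3-dihydro-1,4-benzodioxin-2-yl]methoxy}(tert-butyl)diphenylsilane F3, and nBu4NF in THF then gives 11.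

Step 6. The alkenyl boronate may protodeboronate before transmetalation. During the one-pot acid unmasking, the benzylic C3–O4 bond may ionise, with epimerisation or ring opening, and the liberated catechol may react with the formaldehyde released from the MOM groups. The fallback sets out from 11 and comes back at 14, trading the masked aldehyde for a redox sequence. A Heck reaction with methyl acrylate (Pd(OAc)2, P(o-tol)3, Et3N, DMF, 100 °C) should give methyl (2E)-3-[(2R,3R)-2-(hydroxymethyl)-8-methoxy-3-[3-methoxy-4,5-bis(methoxymethoxy)phenyl]-2,3-dihydro-1,4-benzodioxin-6-yl]prop-2-enoate F4. Reduction with iBu2AlH (CH2Cl2, −78 °C) should give (2E)-3-[(2R,3R)-2-(hydroxymethyl)-8-methoxy-3-[3-methoxy-4,5-bis(methoxymethoxy)phenyl]-2,3-dihydro-1,4-benzodioxin-6-yl]prop-2-en-1-ol F5. MnO2 (CH2Cl2, rt) should oxidise only the allylic alcohol and give 14, which is purified and then deprotected in a separate, shorter acid treatment (3 M HCl, THF, 45 °C) to 15.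

Step 2. The phenoxide, flanked by iodine and methoxy, may alkylate slowly, so that attack of carbonate or phenoxide on the imide carbonyls and loss of the auxiliary compete. The fallback sets out from 2 and comes back at 4, building the imide by N-acylation instead. Alkylation with tert-butyl bromoacetate (K2CO3, DMF, rt) should give tert-butyl (4-bromo-2-iodo-6-methoxyphenoxy)acetate F6. TFA in CH2Cl2 should give (4-bromo-2-iodo-6-methoxyphenoxy)acetic acid F7. Its mixed anhydride (PivCl, Et3N, THF, −20 °C) is treated with (4S)-4-benzyl-1,3-oxazolidin-2-one and LiCl at rt to give 4.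

Further compounds
F1 | step 4 | (1R,2R)-2-(4-bromo-2-iodo-6-methoxyphenoxy)-1-[3-methoxy-4,5-bis(methoxymethoxy)phenyl]propane-1,3-diol | OC[C@@H](Oc1c(I)cc(Br)cc1OC)[C@H](O)c1cc(OC)c(OCOC)c(OCOC)c1
F2 | step 4 | (1R,2R)-2-(4-bromo-2-iodo-6-methoxyphenoxy)-3-[(tert-butyldiphenylsilyl)oxy]-1-[3-methoxy-4,5-bis(methoxymethoxy)phenyl]propan-1-ol | CC(C)(C)[Si](c1ccccc1)(c1ccccc1)OC[C@@H](Oc1c(I)cc(Br)cc1OC)[C@H](O)c1cc(OC)c(OCOC)c(OCOC)c1
F3 | step 4 | {[(2R,3R)-6-bromo-8-methoxy-3-[3-methoxy-4,5-bis(methoxymethoxy)phenyl]-2,3-dihydro-1,4-benzodioxin-2-yl]methoxy}(tert-butyl)diphenylsilane | CC(C)(C)[Si](c1ccccc1)(c1ccccc1)OC[C@H]1Oc2c(OC)cc(Br)cc2O[C@@H]1c1cc(OC)c(OCOC)c(OCOC)c1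
F4 | step 6 | methyl (2E)-3-[(2R,3R)-2-(hydroxymethyl)-8-methoxy-3-[3-methoxy-4,5-bis(methoxymethoxy)phenyl]-2,3-dihydro-1,4-benzodioxin-6-yl]prop-2-enoate | OC[C@H]1Oc2c(OC)cc(/C=C/C(=O)OC)cc2O[C@@H]1c1cc(OC)c(OCOC)c(OCOC)c1
F5 | step 6 | (2E)-3-[(2R,3R)-2-(hydroxymethyl)-8-methoxy-3-[3-methoxy-4,5-bis(methoxymethoxy)phenyl]-2,3-dihydro-1,4-benzodioxin-6-yl]prop-2-en-1-ol | OC[C@H]1Oc2c(OC)cc(/C=C/CO)cc2O[C@@H]1c1cc(OC)c(OCOC)c(OCOC)c1
F6 | step 2 | tert-butyl (4-bromo-2-iodo-6-methoxyphenoxy)acetate | CC(C)(C)OC(=O)COc1c(I)cc(Br)cc1OC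
F7 | step 2 | (4-bromo-2-iodo-6-methoxyphenoxy)acetic acid | OC(=O)COc1c(I)cc(Br)cc1OC
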